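**Retrosynthetic overview**

1. Target 16 ⇐ bis-MOM flavanone 15 by acidic removal of the two MOM ethers (last step).
2. The six-membered pyranone ring of 15 ⇐ the five-membered furanone ring of racemic 2-(iodomethyl)-2-phenylbenzofuran-3(2H)-one 11, by a radical one-carbon ring expansion (Dowd–Beckwith 1,2-acyl shift). The CH2I carbon becomes C3, and C2 is set in the same operation by enantioselective H-atom transfer to the planar C2 radical, so both enantiomers of 11 converge.
3. Enabling feature: the quaternary C2 of the furanone ring carries the CH2I arm next to the C3 aryl ketone (the 3-exo acceptor). C2 is also flanked by ring O1 and the phenyl group, which stabilise the radical left at C2 when the C2–C3 bond breaks.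
4. 11 ⇐ C2-alkylation of 2-phenylbenzofuranone 9 ⇐ Dieckmann/dealkoxycarbonylation of diester ether 7 ⇐ O-alkylation of salicylate 5 ⇐ MOM protection and C-diprenylation of mirror-symmetric methyl 2,4,6-trihydroxybenzoate 1 (equivalent ring carbons and ortho-OH groups, so no regiochemical choice).
5. Ring order: benzene ring purchased; five-membered O-heterocycle (step 4); six-membered pyranone from it (step 6).

Key step: step 6

Assumption: the face selectivity of the D-manno thiol catalyst toward radical 14 is taken to favour 2S; if the opposite sense prevails, the mirror-image (L-manno) thiol would be used without other change.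

**Route**

Step 1
Reactants: 1 methyl 2,4,6-trihydroxybenzoate; 2 prenyl bromide (1-bromo-3-methylbut-2-ene)
Product: 3 methyl 2,4,6-trihydroxy-3,5-bis(3-methylbut-2-en-1-yl)benzoate
Conditions: NaOMe (3 equiv), 2 (2.2 equiv), MeOH, 0 °C → rt
Reagents that add atoms: prenyl bromide (compound 2), CC(C)=CCBr
Why: C-prenylation of a phloroglucinol-type phenoxide, where the protic solvent steers the soft allylic bromide to the two equivalent ring carbons C3 and C5 of the mirror-symmetric ester, so only the degree of alkylation has to be controlled by stoichiometry.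

Step 2
Reactants: 3; 4 chloromethyl methyl ether (MOMCl)
Product: 5 methyl 2-hydroxy-4,6-bis(methoxymethoxy)-3,5-bis(3-methylbut-2-en-1-yl)benzoate
Conditions: MOMCl (2.2 equiv), iPr2NEt (3 equiv), CH2Cl2, 0 °C → rt
Reagents that add atoms: chloromethyl methyl ether (compound 4), COCCl
Why: MOM etherification under amine base should take the 4-OH and one of the two equivalent ortho OH groups, while the last OH stays free because it is hindered and hydrogen-bonded to the ester carbonyl.

Step 3
Reactants: 5; 6 methyl 2-bromo-2-phenylacetate (racemic)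
Product: 7 methyl 2-(2-methoxy-2-oxo-1-phenylethoxy)-4,6-bis(methoxymethoxy)-3,5-bis(3-methylbut-2-en-1-yl)benzoate (racemic)
Conditions: 6 (1.3 equiv), Cs2CO3 (1.5 equiv), DMF, rt → 50 °C
Reagents that add atoms: methyl 2-bromo-2-phenylacetate (compound 6), COC(=O)C(Br)c1ccccc1
Why: Williamson ether synthesis (SN2) of the caesium phenoxide on the activated benzylic α-bromo ester; the new stereocentre forms as a racemate, which is irrelevant because this carbon becomes trigonal again before the key step.

Step 4
Reactants: 7
Product: 9 4,6-bis(methoxymethoxy)-5,7-bis(3-methylbut-2-en-1-yl)-2-phenylbenzofuran-3(2H)-one (racemic, C2–H labile), via quaternary β-keto ester 8 (not isolated)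
Conditions: NaOMe (2 equiv), MeOH/THF (degassed), 60 °C; then AcOH, 0 °C; handled under argon
Reagents that add atoms: none
Why: Dieckmann condensation of the stabilised ester enolate onto the aryl ester (5-exo-trig) should give the non-enolisable β-keto ester 8, which methoxide cleaves at the exocyclic ester (retro-Claisen dealkoxycarbonylation) because the aromatic 3-oxidobenzofuran enolate is by far the best leaving group; the acidic quench then gives 9.

Step 5
Reactants: 9; 10 diiodomethane
Product: 11 2-(iodomethyl)-4,6-bis(methoxymethoxy)-5,7-bis(3-methylbut-2-en-1-yl)-2-phenylbenzofuran-3(2H)-one (racemic)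
Conditions: NaH (1.1 equiv), THF (degassed), 0 °C; then CH2I2 (10 equiv), 50 °C, dark
Reagents that add atoms: diiodomethane (compound 10), ICI
Why: C-alkylation of the sodium enolate with excess diiodomethane, the way Dowd–Beckwith precursors are made from β-keto esters, should build the racemic quaternary C2 with its iodomethyl arm, the sodium counter-ion in THF and the soft iodide favouring C over O.

Step 6
Reactants: 11
Product: 15 (S)-5,7-bis(methoxymethoxy)-6,8-bis(3-methylbut-2-en-1-yl)-2-phenylchroman-4-one, via primary alkyl radical 12 (not isolated), via cyclopropyloxyl radical 13 (not isolated), via chromanon-2-yl radical 14 (not isolated)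
Conditions: 4CzIPN (2 mol %), 2,3,4,6-tetra-O-acetyl-1-thio-β-D-mannopyranose (10 mol %), Et3N (3 equiv), H2O (10 equiv), MeCN (0.02 M, degassed), 450 nm LEDs, 0 °C
Reagents that add atoms: none
Why: Proposed new method: a Dowd–Beckwith one-carbon ring expansion terminated by enantioselective hydrogen-atom transfer, in which iodine-atom abstraction from 11 by the α-aminoalkyl radical formed from Et3N (photoredox halogen-atom transfer) gives primary radical 12, which adds 3-exo-trig to the C3 aryl ketone to give cyclopropyloxyl radical 13, and β-scission of the old C2–C3 bond then opens 13 to the chroman-4-on-2-yl radical 14, so the furanone becomes the pyranone by a net 1,2-acyl shift with the former CH2I carbon as C3. The closest known reaction types are the tin-hydride Dowd–Beckwith expansion of α-(halomethyl) cyclic β-keto esters, the amine-mediated photoredox hydrodehalogenation of alkyl iodides with a thiol co-catalyst, and enantioselective H transfer from homochiral carbohydrate thiols to cyclic tertiary α-oxy radicals in radical-chain hydrosilylation. No ring is closed by a cyclisation in the usual sense: the only closure is the transient 3-exo-trig cyclopropane, and the six-membered ring arises from it by fragmentation. The C2 stereocentre is created when the planar, benzylic, α-aryloxy radical 14 takes H from the homochiral thiol, with the catalyst alone controlling the face, so both enantiomers of 11 should converge on one configuration. The step needs the 1,2-acyl shift to outrun direct reduction of 12 and the neophyl 1,2-phenyl shift; the low stationary thiol concentration, the conjugated aryl ketone as acceptor and the doubly stabilised (phenyl, O1) product radical should secure this, and the nucleophilic α-aminoalkyl radical should leave the electron-rich prenyl alkenes untouched.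

Step 7
Reactants: 15
Product: 16 (S)-5,7-dihydroxy-6,8-bis(3-methylbut-2-en-1-yl)-2-phenylchroman-4-one (target)
Conditions: 3 M aq. HCl/MeOH (1:4), 45 °C
Reagents that add atoms: none
Why: Acid-catalysed acetal exchange of the two MOM ethers with methanol should free both phenols under conditions that avoid base (no retro-oxa-Michael racemisation at C2) and are mild enough for the prenyl double bonds.

**Compound list**

1 | methyl 2,4,6-trihydroxybenzoate | COC(=O)c1c(O)cc(O)cc1O | starting material
2 | prenyl bromide (1-bromo-3-methylbut-2-ene) | CC(C)=CCBr | starting material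
3 | methyl 2,4,6-trihydroxy-3,5-bis(3-methylbut-2-en-1-yl)benzoate | COC(=O)c1c(O)c(CC=C(C)C)c(O)c(CC=C(C)C)c1O | intermediate
4 | chloromethyl methyl ether | COCCl | starting material
5 | methyl 2-hydroxy-4,6-bis(methoxymethoxy)-3,5-bis(3-methylbut-2-en-1-yl)benzoate | COC(=O)c1c(O)c(CC=C(C)C)c(OCOC)c(CC=C(C)C)c1OCOC | intermediate
6 | methyl 2-bromo-2-phenylacetate (racemic) | COC(=O)C(Br)c1ccccc1 | starting material
7 | methyl 2-(2-methoxy-2-oxo-1-phenylethoxy)-4,6-bis(methoxymethoxy)-3,5-bis(3-methylbut-2-en-1-yl)benzoate (racemic) | COC(=O)C(Oc1c(CC=C(C)C)c(OCOC)c(CC=C(C)C)c(OCOC)c1C(=O)OC)c1ccccc1 | intermediate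
8 | methyl 4,6-bis(methoxymethoxy)-5,7-bis(3-methylbut-2-en-1-yl)-3-oxo-2-phenyl-2,3-dihydrobenzofuran-2-carboxylate (racemic) | COC(=O)C1(c2ccccc2)Oc2c(CC=C(C)C)c(OCOC)c(CC=C(C)C)c(OCOC)c2C1=O | intermediate (not isolated)
9 | 4,6-bis(methoxymethoxy)-5,7-bis(3-methylbut-2-en-1-yl)-2-phenylbenzofuran-3(2H)-one (racemic) | O=C1C(c2ccccc2)Oc2c(CC=C(C)C)c(OCOC)c(CC=C(C)C)c(OCOC)c12 | intermediate
10 | diiodomethane | ICI | starting material
11 | 2-(iodomethyl)-4,6-bis(methoxymethoxy)-5,7-bis(3-methylbut-2-en-1-yl)-2-phenylbenzofuran-3(2H)-one (racemic) | O=C1C(CI)(c2ccccc2)Oc2c(CC=C(C)C)c(OCOC)c(CC=C(C)C)c(OCOC)c12 | intermediate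
12 | (3-oxo-2-phenyl-2,3-dihydrobenzofuran-2-yl)methyl radical, 4,6-bis(methoxymethoxy)-5,7-diprenyl substituted | [CH2]C1(c2ccccc2)Oc2c(CC=C(C)C)c(OCOC)c(CC=C(C)C)c(OCOC)c2C1=O | intermediate (not isolated)
13 | cyclopropane-fused benzofuranyl-oxyl radical (cyclopropane made of the CH2 carbon, C2 and C3; O-centred radical on C3) | [O]C12CC1(c1ccccc1)Oc1c(CC=C(C)C)c(OCOC)c(CC=C(C)C)c(OCOC)c12 | intermediate (not isolated)
14 | 5,7-bis(methoxymethoxy)-4-oxo-2-phenyl-6,8-diprenylchroman-2-yl radical | O=C1C[C](c2ccccc2)Oc2c(CC=C(C)C)c(OCOC)c(CC=C(C)C)c(OCOC)c12 | intermediate (not isolated)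
15 | (S)-5,7-bis(methoxymethoxy)-6,8-bis(3-methylbut-2-en-1-yl)-2-phenylchroman-4-one | O=C1C[C@@H](c2ccccc2)Oc2c(CC=C(C)C)c(OCOC)c(CC=C(C)C)c(OCOC)c12 | intermediate
16 | (S)-5,7-dihydroxy-6,8-bis(3-methylbut-2-en-1-yl)-2-phenylchroman-4-one | CC(C)=CCc1c(O)c(CC=C(C)C)c2c(c1O)C(=O)C[C@@H](c1ccccc1)O2 | target

**Step count and risks**

Total step count: 7. Longest linear sequence: 7 steps (1 → 16).

Steps most likely to fail:

1. Step 6 (Proposed new method). Hydrogen delivery to the planar radical 14 may show poor facial selectivity, the thiyl radical may re-abstract the C2 hydrogen and erode the enantiomeric purity, or 12 may be reduced before the acyl shift. Fallback, from 11 back to 15: the classical tin-hydride Dowd–Beckwith expansion (Bu3SnH by syringe pump, AIBN, benzene, 80 °C) should give the racemic 5,7-bis(methoxymethoxy)-6,8-diprenylflavanone F1. A kinetic resolution by Noyori asymmetric transfer hydrogenation (RuCl(p-cymene)[(R,R)-TsDPEN], HCO2H/Et3N, rt) should then reduce the 2R ketone to the cis-(2R,4R)-flavan-4-ol F2 and leave (S)-15, which is separated by chromatography.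

2. Step 5. The ambident, aromatic enolate of 9 may be alkylated on oxygen instead of carbon, or two enolates may be bridged by one CH2. Fallback, from 9 back to 11: a formaldehyde aldol reaction (37 % aq. HCHO, cat. Et3N, THF, rt), which is C-selective, should give the 2-(hydroxymethyl) ketone F3. Appel-type iodination (PPh3, I2, imidazole, toluene, 70 °C) then converts F3 into 11.

3. Step 1. The degree and site of prenylation may be poorly controlled (mono-, geminal di- and O-prenylation beside the wanted 3,5-di-C-prenylation). Fallback, from 1 back to 5: MOMCl (compound 4)/iPr2NEt should give methyl 2-hydroxy-4,6-bis(methoxymethoxy)benzoate F4. N-Iodosuccinimide (2.2 equiv, DMF, 0 °C) should iodinate the two free ring positions to give methyl 2-hydroxy-3,5-diiodo-4,6-bis(methoxymethoxy)benzoate F5. A twofold Stille coupling with tributyl(3-methylbut-2-en-1-yl)stannane (Pd(PPh3)4, DMF, 80 °C) then installs both prenyl groups and gives 5 directly.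

**Further compounds**

F1 | step 6 | racemic 5,7-bis(methoxymethoxy)-6,8-bis(3-methylbut-2-en-1-yl)-2-phenylchroman-4-one | O=C1CC(c2ccccc2)Oc2c(CC=C(C)C)c(OCOC)c(CC=C(C)C)c(OCOC)c12
F2 | step 6 | (2R,4R)-5,7-bis(methoxymethoxy)-6,8-bis(3-methylbut-2-en-1-yl)-2-phenylchroman-4-ol (2,4-cis) | O[C@@H]1C[C@H](c2ccccc2)Oc2c(CC=C(C)C)c(OCOC)c(CC=C(C)C)c(OCOC)c21
F3 | step 5 | 2-(hydroxymethyl)-4,6-bis(methoxymethoxy)-5,7-bis(3-methylbut-2-en-1-yl)-2-phenylbenzofuran-3(2H)-one (racemic) | O=C1C(CO)(c2ccccc2)Oc2c(CC=C(C)C)c(OCOC)c(CC=C(C)C)c(OCOC)c12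
F4 | step 1 | methyl 2-hydroxy-4,6-bis(methoxymethoxy)benzoate | COC(=O)c1c(O)cc(OCOC)cc1OCOC
F5 | step 1 | methyl 2-hydroxy-3,5-diiodo-4,6-bis(methoxymethoxy)benzoate | COC(=O)c1c(O)c(I)c(OCOC)c(I)c1OCOC
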